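**Plan**

1. The two MOM ethers are removed last. The C2–H of the pyranone (ring C) is traced back to a C2 carboxyl, which is tied to the 2'-oxygen of ring B as a six-membered lactone.
2. That lactone is cut at the C3–C1' bond (key disconnection), giving a 2-iodoaryl chromone-2-carboxylate. The ester C–O bond is then cut to give acid 6 and iodophenol 14.
3. Acid 6 is traced to 2,4-dihydroxyacetophenone and diethyl oxalate. Iodophenol 14 is traced, through its aryl–prenyl bond, to 4-bromo-3-methoxyphenol and prenyl bromide.
4. Forward: rings A and C are built first (step 1) and the ring B fragment is prepared (steps 4–7). The ester union (step 8) is followed by closure of the lactone ring with formation of C3–C1' (step 9). The bridge is then opened, the carboxyl is lost as CO2 and the phenols are freed (steps 10–12).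
5. Enabling feature: the 2'-hydroxyl sits on the ring B carbon next to C1', and C2 of ring C bears only hydrogen in the target. A carboxyl on C2 can therefore be esterified by the 2'-oxygen, hold C1' over C3, and be excised afterwards.
6. Stereochemistry: the target has no stereocentre and the prenyl olefin carries two identical methyl groups, so nothing has to be controlled.

Key step: step 9

Remark: isoflavone numbering is used throughout (O1, C2, C3, C4 in ring C; C5–C8 in ring A; primed positions in ring B).

**Route**

Step 1
Reactants: 1 2,4-dihydroxyacetophenone; 2 diethyl oxalate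
Product: 4 ethyl 7-hydroxy-4-oxo-4H-chromene-2-carboxylate, via diketo ester 3 (not isolated)
Conditions: NaOEt (4 equiv), EtOH, reflux; then conc. HCl, EtOH, reflux
Reagents that add atoms: diethyl oxalate (2), CCOC(=O)C(=O)OCC
Why: Claisen condensation of the acetophenone enolate with the oxalate should give the 2,4-diketo ester, which on acidification cyclodehydrates through the ortho phenol to the chromone-2-carboxylate (classical oxalate chromone synthesis).

Step 2
Reactants: 4 ethyl 7-hydroxy-4-oxo-4H-chromene-2-carboxylate
Product: 5 ethyl 7-(methoxymethoxy)-4-oxo-4H-chromene-2-carboxylate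
Conditions: MOMCl (1.3 equiv), K2CO3, acetone, 0 °C to rt
Reagents that add atoms: chloromethyl methyl ether, COCCl
Why: Williamson-type O-alkylation of the only phenol, which is acidic because it is conjugated with the C4 carbonyl, should proceed cleanly with carbonate.

Step 3
Reactants: 5 ethyl 7-(methoxymethoxy)-4-oxo-4H-chromene-2-carboxylate
Product: 6 7-(methoxymethoxy)-4-oxo-4H-chromene-2-carboxylic acid
Conditions: LiOH·H2O (1.5 equiv), THF/H2O, 0 °C; then 1 M HCl to pH 2–3 at 0 °C
Reagents that add atoms: lithium hydroxide, [Li+].[OH-]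
Why: Saponification of the activated ester is faster than hydroxide attack on the pyranone in the cold, and the aryl MOM acetal should survive a brief cold acidification.

Step 4
Reactants: 7 4-bromo-3-methoxyphenol
Product: 8 (4-bromo-3-methoxyphenoxy)(tert-butyl)dimethylsilane
Conditions: TBSCl (1.2 equiv), imidazole (2.5 equiv), DMF, rt
Reagents that add atoms: tert-butyldimethylsilyl chloride, CC(C)(C)[Si](C)(C)Cl
Why: Imidazole-promoted silylation masks the acidic phenol so that the bromide can be exchanged for lithium in the next step.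

Step 5
Reactants: 8 (4-bromo-3-methoxyphenoxy)(tert-butyl)dimethylsilane; 9 prenyl bromide
Product: 12 tert-butyl[3-methoxy-4-(3-methylbut-2-en-1-yl)phenoxy]dimethylsilane, via aryllithium 10 (not isolated), via arylcopper 11 (not isolated)
Conditions: n-BuLi (1.05 equiv), THF, −78 °C; CuBr·SMe2 (1.0 equiv), −78 to −40 °C; prenyl bromide (1.3 equiv), −78 to 0 °C
Reagents that add atoms: prenyl bromide (9), CC(C)=CCBr
Why: Bromine–lithium exchange, transmetalation to the arylcopper and allylic substitution at the unhindered CH2 terminus should give the linear prenyl arene; the silyloxy group is para to the metalated carbon and cannot migrate.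

Step 6
Reactants: 12 tert-butyl[3-methoxy-4-(3-methylbut-2-en-1-yl)phenoxy]dimethylsilane
Product: 13 3-methoxy-4-(3-methylbut-2-en-1-yl)phenol
Conditions: TBAF (1.1 equiv), THF, 0 °C; aq. NH4Cl
Reagents that add atoms: none
Why: Fluoride-induced cleavage of the aryl silyl ether is fast and leaves the olefin and the methyl ether untouched.

Step 7
Reactants: 13 3-methoxy-4-(3-methylbut-2-en-1-yl)phenol
Product: 14 2-iodo-5-methoxy-4-(3-methylbut-2-en-1-yl)phenol
Conditions: NIS (1.0 equiv), MeCN, −20 to 0 °C, dark, no acid additive
Reagents that add atoms: N-iodosuccinimide, O=C1CCC(=O)N1I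
Why: Electrophilic aromatic iodination should go to the carbon ortho to the hydroxyl and para to the methoxy group, since the other activated carbon is flanked by both oxygens and hindered, and the very electron-rich ring should outrun the olefin in the absence of acid.

Step 8
Reactants: 6 7-(methoxymethoxy)-4-oxo-4H-chromene-2-carboxylic acid; 14 2-iodo-5-methoxy-4-(3-methylbut-2-en-1-yl)phenol
Product: 15 2-iodo-5-methoxy-4-(3-methylbut-2-en-1-yl)phenyl 7-(methoxymethoxy)-4-oxo-4H-chromene-2-carboxylate
Conditions: EDC·HCl (1.5 equiv), DMAP (0.2 equiv), CH2Cl2, 0 °C to rt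
Reagents that add atoms: none
Why: Steglich esterification through the acylpyridinium ion acylates the hindered ortho-iodophenol under neutral conditions that spare the MOM acetal and the prenyl group.

Step 9
Reactants: 15 2-iodo-5-methoxy-4-(3-methylbut-2-en-1-yl)phenyl 7-(methoxymethoxy)-4-oxo-4H-chromene-2-carboxylate
Product: 16 3-methoxy-9-(methoxymethoxy)-2-(3-methylbut-2-en-1-yl)chromeno[3,4-b]chromene-6,12-dione (bridged lactone: C2 carboxyl esterified by the 2'-oxygen and C3 bonded to C1')
Conditions: Pd(OAc)2 (10 mol%), PCy3·HBF4 (20 mol%), K2CO3 (2 equiv), PivOH (30 mol%), dry DMA, 100 °C, argon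
Reagents that add atoms: none
Why: Pd(OAc)2 is reduced by the phosphine to zerovalent palladium, which inserts into the C1'–I bond; after exchange of iodide for pivalate, the aryl divalent palladium species, held over the pyranone by the ester bridge, cleaves the C3–H bond by concerted metalation–deprotonation, and reductive elimination forms C3–C1' and returns zerovalent palladium. The closest known reaction type is the palladium-catalysed intramolecular direct arylation of 2-haloaryl arene- and heteroarenecarboxylates to benzo-fused six-membered lactones (biaryl lactone synthesis). The lactone ring closes by C–C reductive elimination from a seven-membered palladacycle (Pd, C1', C2', O, carbonyl C, C2, C3), which contracts to the six-membered ring; if a Heck-type insertion competes, it is a 6-endo attack on the C2=C3 bond and leads to the same product. No stereocentre is formed. The step needs site selectivity, secured because C3–H is the only C–H the three-atom tether can bring to palladium, and chemoselectivity, secured because the prenyl olefin is meta to the metalated carbon and cannot reach it, the MOM acetal is inert to carbonate, and dry DMA with sparingly soluble K2CO3 limits cleavage of the aryl ester.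

Step 10
Reactants: 16 3-methoxy-9-(methoxymethoxy)-2-(3-methylbut-2-en-1-yl)chromeno[3,4-b]chromene-6,12-dione
Product: 19 7-(methoxymethoxy)-3-[4-methoxy-2-(methoxymethoxy)-5-(3-methylbut-2-en-1-yl)phenyl]-4-oxo-4H-chromene-2-carboxylic acid, via dipotassium salt 17 (not isolated), via methoxymethyl ester 18 (not isolated)
Conditions: KOH (2.2 equiv), THF/H2O, 0 °C to rt; evaporate, toluene azeotrope; MOMCl (3 equiv), K2CO3, DMF, 0 °C to rt; aq. KOH, 0 °C; then 1 M HCl to pH 3 at 0 °C
Reagents that add atoms: potassium hydroxide, [K+].[OH-]; chloromethyl methyl ether, COCCl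
Why: Saponification of the aryl ester lactone gives a phenoxide–carboxylate that cannot reclose; alkylating both oxygens and then hydrolysing only the labile acyloxymethyl ester should leave the 2'-oxygen capped, so that the free acid cannot relactonise.

Step 11
Reactants: 19 7-(methoxymethoxy)-3-[4-methoxy-2-(methoxymethoxy)-5-(3-methylbut-2-en-1-yl)phenyl]-4-oxo-4H-chromene-2-carboxylic acid
Product: 20 7-(methoxymethoxy)-3-[4-methoxy-2-(methoxymethoxy)-5-(3-methylbut-2-en-1-yl)phenyl]-4H-chromen-4-one
Conditions: Ag2CO3 (10 mol%), AcOH (5 mol%), DMSO, 120 °C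
Reagents that add atoms: none
Why: Silver-catalysed protodecarboxylation of a heteroaromatic acid with an alpha ring oxygen and an ortho substituent should extrude CO2 from the silver carboxylate and protonate the C2–silver species; it is the low-temperature counterpart of the thermal decarboxylation that closes the Baker–Ollis isoflavone synthesis.

Step 12
Reactants: 20 7-(methoxymethoxy)-3-[4-methoxy-2-(methoxymethoxy)-5-(3-methylbut-2-en-1-yl)phenyl]-4H-chromen-4-one
Product: 21 7-hydroxy-3-[2-hydroxy-4-methoxy-5-(3-methylbut-2-en-1-yl)phenyl]-4H-chromen-4-one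
Conditions: p-TsOH·H2O (0.5 equiv), MeOH/THF, 45 °C
Reagents that add atoms: none
Why: Acid-catalysed acetal exchange with methanol removes both MOM groups; the prenyl group has no ortho hydroxyl (its neighbours are the methoxy carbon and C6'–H), so chroman formation is not possible under these mild conditions.

**Compound list**

1 | 2,4-dihydroxyacetophenone | CC(=O)c1ccc(O)cc1O | starting material
2 | diethyl oxalate | CCOC(=O)C(=O)OCC | starting material
3 | ethyl 4-(2,4-dihydroxyphenyl)-2,4-dioxobutanoate (present as its sodium enolate, not isolated) | CCOC(=O)C(=O)CC(=O)c1ccc(O)cc1O | intermediate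
4 | ethyl 7-hydroxy-4-oxo-4H-chromene-2-carboxylate | CCOC(=O)c1cc(=O)c2ccc(O)cc2o1 | intermediate
5 | ethyl 7-(methoxymethoxy)-4-oxo-4H-chromene-2-carboxylate | CCOC(=O)c1cc(=O)c2ccc(OCOC)cc2o1 | intermediate
6 | 7-(methoxymethoxy)-4-oxo-4H-chromene-2-carboxylic acid | OC(=O)c1cc(=O)c2ccc(OCOC)cc2o1 | intermediate
7 | 4-bromo-3-methoxyphenol | COc1cc(O)ccc1Br | starting material
8 | (4-bromo-3-methoxyphenoxy)(tert-butyl)dimethylsilane | COc1cc(O[Si](C)(C)C(C)(C)C)ccc1Br | intermediate
9 | prenyl bromide (1-bromo-3-methylbut-2-ene) | CC(C)=CCBr | starting material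
10 | [4-(tert-butyldimethylsilyloxy)-2-methoxyphenyl]lithium (not isolated) | [Li]c1ccc(O[Si](C)(C)C(C)(C)C)cc1OC | intermediate
11 | [4-(tert-butyldimethylsilyloxy)-2-methoxyphenyl]copper (not isolated) | [Cu]c1ccc(O[Si](C)(C)C(C)(C)C)cc1OC | intermediate
12 | tert-butyl[3-methoxy-4-(3-methylbut-2-en-1-yl)phenoxy]dimethylsilane | COc1cc(O[Si](C)(C)C(C)(C)C)ccc1CC=C(C)C | intermediate
13 | 3-methoxy-4-(3-methylbut-2-en-1-yl)phenol | COc1cc(O)ccc1CC=C(C)C | intermediate
14 | 2-iodo-5-methoxy-4-(3-methylbut-2-en-1-yl)phenol | COc1cc(O)c(I)cc1CC=C(C)C | intermediate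
15 | 2-iodo-5-methoxy-4-(3-methylbut-2-en-1-yl)phenyl 7-(methoxymethoxy)-4-oxo-4H-chromene-2-carboxylate | O=C(Oc1cc(OC)c(CC=C(C)C)cc1I)c1cc(=O)c2ccc(OCOC)cc2o1 | intermediate
16 | 3-methoxy-9-(methoxymethoxy)-2-(3-methylbut-2-en-1-yl)chromeno[3,4-b]chromene-6,12-dione | O=C1Oc2cc(OC)c(CC=C(C)C)cc2-c2c1oc1cc(OCOC)ccc1c2=O | intermediate
17 | dipotassium 7-(methoxymethoxy)-3-[4-methoxy-2-oxido-5-(3-methylbut-2-en-1-yl)phenyl]-4-oxo-4H-chromene-2-carboxylate (not isolated) | [K+].[K+].[O-]C(=O)c1oc2cc(OCOC)ccc2c(=O)c1-c1cc(CC=C(C)C)c(OC)cc1[O-] | intermediate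
18 | methoxymethyl 7-(methoxymethoxy)-3-[4-methoxy-2-(methoxymethoxy)-5-(3-methylbut-2-en-1-yl)phenyl]-4-oxo-4H-chromene-2-carboxylate (not isolated) | COCOC(=O)c1oc2cc(OCOC)ccc2c(=O)c1-c1cc(CC=C(C)C)c(OC)cc1OCOC | intermediate
19 | 7-(methoxymethoxy)-3-[4-methoxy-2-(methoxymethoxy)-5-(3-methylbut-2-en-1-yl)phenyl]-4-oxo-4H-chromene-2-carboxylic acid | OC(=O)c1oc2cc(OCOC)ccc2c(=O)c1-c1cc(CC=C(C)C)c(OC)cc1OCOC | intermediate
20 | 7-(methoxymethoxy)-3-[4-methoxy-2-(methoxymethoxy)-5-(3-methylbut-2-en-1-yl)phenyl]-4H-chromen-4-one | COCOc1ccc2c(c1)occ(-c1cc(CC=C(C)C)c(OC)cc1OCOC)c2=O | intermediate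
21 | 7-hydroxy-3-[2-hydroxy-4-methoxy-5-(3-methylbut-2-en-1-yl)phenyl]-4H-chromen-4-one | COc1cc(O)c(-c2coc3cc(O)ccc3c2=O)cc1CC=C(C)C | target

**Step count**

Total: 12 steps. Longest linear sequence: 9 steps (steps 4, 5, 6, 7, 8, 9, 10, 11, 12, from 4-bromo-3-methoxyphenol). The chromone branch (steps 1–3) joins at step 8.

**Steps most likely to fail, with fallbacks**

Step 9. The activated aryl ester may be cleaved by carbonate or pivalate before cyclisation, the iodide may be lost by protodehalogenation, or metalation of the electron-poor C3–H may be too slow. The fallback gives up the ester bridge and forms the same C3–C1' bond by an intermolecular Suzuki–Miyaura coupling. It sets out from 1 and 14 and returns to the route at 20, so that steps 8–11 fall away.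
- From 1, selective alkylation of the non-chelated 4-hydroxyl (MOMCl, K2CO3, acetone) should give 1-[2-hydroxy-4-(methoxymethoxy)phenyl]ethanone F1.
- Heating F1 with N,N-dimethylformamide dimethyl acetal should give the enaminone (E)-3-(dimethylamino)-1-[2-hydroxy-4-(methoxymethoxy)phenyl]prop-2-en-1-one F2.
- Iodine in CHCl3 with pyridine should cyclise F2 to 3-iodo-7-(methoxymethoxy)-4H-chromen-4-one F3.
- From 14, MOMCl and i-Pr2NEt should give 1-iodo-4-methoxy-2-(methoxymethoxy)-5-(3-methylbut-2-en-1-yl)benzene F4.
- Iodine–magnesium exchange on F4 with i-PrMgCl·LiCl and a quench with 2-isopropoxy-4,4,5,5-tetramethyl-1,3,2-dioxaborolane should give 2-[4-methoxy-2-(methoxymethoxy)-5-(3-methylbut-2-en-1-yl)phenyl]-4,4,5,5-tetramethyl-1,3,2-dioxaborolane F5.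
- Coupling of F3 with F5 (Pd(PPh3)4, Na2CO3, DME/H2O, 80 °C) should give 20.

Step 11. Extrusion of CO2 at the hindered C2 may be slow, and on prolonged heating the substrate's own acidity may strip the 2'-MOM group, after which the phenol recloses the lactone. The fallback removes the carboxyl carbon together with C2 and then puts C2 back. It sets out from 19 and returns at 20.
- Boiling aqueous-ethanolic KOH should open the pyranone of 19 and expel C2 with its carboxyl as oxalate by retro-Claisen cleavage, giving the deoxybenzoin 1-[2-hydroxy-4-(methoxymethoxy)phenyl]-2-[4-methoxy-2-(methoxymethoxy)-5-(3-methylbut-2-en-1-yl)phenyl]ethanone F6.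
- Heating F6 with N,N-dimethylformamide dimethyl acetal in toluene should insert the missing CH and reclose ring C (classical deoxybenzoin route to isoflavones), giving 20.

Step 7. The iodinating agent may attack the trisubstituted olefin instead of the ring, or iodinate the carbon between the two oxygens. The fallback carries a much less nucleophilic allyl group through the iodination and builds the prenyl terminus afterwards. It sets out from 8 and returns at 14.
- Bromine–lithium exchange on 8, CuBr·SMe2 and allyl bromide (as in step 5) should give (4-allyl-3-methoxyphenoxy)(tert-butyl)dimethylsilane F7.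
- TBAF should give 4-allyl-3-methoxyphenol F8.
- NIS in MeCN should give 4-allyl-2-iodo-5-methoxyphenol F9.
- Cross-metathesis of F9 with excess 2-methylbut-2-ene (second-generation Grubbs catalyst, CH2Cl2, 40 °C) should give 14.

**Further compounds**

F1 | step 9 | 1-[2-hydroxy-4-(methoxymethoxy)phenyl]ethanone | CC(=O)c1ccc(OCOC)cc1O
F2 | step 9 | (E)-3-(dimethylamino)-1-[2-hydroxy-4-(methoxymethoxy)phenyl]prop-2-en-1-one | CN(C)/C=C/C(=O)c1ccc(OCOC)cc1O
F3 | step 9 | 3-iodo-7-(methoxymethoxy)-4H-chromen-4-one | COCOc1ccc2c(c1)occ(I)c2=O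
F4 | step 9 | 1-iodo-4-methoxy-2-(methoxymethoxy)-5-(3-methylbut-2-en-1-yl)benzene | COCOc1cc(OC)c(CC=C(C)C)cc1I
F5 | step 9 | 2-[4-methoxy-2-(methoxymethoxy)-5-(3-methylbut-2-en-1-yl)phenyl]-4,4,5,5-tetramethyl-1,3,2-dioxaborolane | COCOc1cc(OC)c(CC=C(C)C)cc1B1OC(C)(C)C(C)(C)O1
F6 | step 11 | 1-[2-hydroxy-4-(methoxymethoxy)phenyl]-2-[4-methoxy-2-(methoxymethoxy)-5-(3-methylbut-2-en-1-yl)phenyl]ethanone | COCOc1ccc(C(=O)Cc2cc(CC=C(C)C)c(OC)cc2OCOC)c(O)c1
F7 | step 7 | (4-allyl-3-methoxyphenoxy)(tert-butyl)dimethylsilane | C=CCc1ccc(O[Si](C)(C)C(C)(C)C)cc1OC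
F8 | step 7 | 4-allyl-3-methoxyphenol | C=CCc1ccc(O)cc1OC
F9 | step 7 | 4-allyl-2-iodo-5-methoxyphenol | C=CCc1cc(I)c(O)cc1OC
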